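## The problem

Target 21 is a trans-2,3-diaryl-2,3-dihydrobenzofuran. Its five-membered ring (O1, C2, C3, C3a, C7a) is fused to ring A, which carries a hydroxyl at C4 and a 6-hydroxybenzofuran-2-yl group at C6; C2 bears a 4-hydroxyphenyl and C3 a 3,5-dihydroxyphenyl group. The only stereocentres are C2 and C3, both S and trans to each other. Trans is the more stable arrangement, so one centre can steer the other, but the absolute configuration has to come from a catalyst, and C2, which can be made by adding an aryl group to an enone, is the better place for it. Three features are fragile: the five phenols, which are easily oxidised and must stay masked to the end; the O1–C2 bond, a benzylic ether para to an oxygen on the C2 aryl ring, which acid can ionise; and the doubly benzylic C3–H, whose loss from such a cation would give an achiral triarylethylene. Four aryl–carbon bonds leave the small core, so the benzofuran (at C6) and the resorcinol ring (at C3) should be attached as separate pieces. The feature that opens the structure is that O1, C2 with its para-oxygenated aryl group, C3 and the 4,6-dioxygenated ring A are the atoms of a 5,7-dioxygenated flavanone whose carbonyl carbon has been pushed out of the ring. If ring A migrates from the carbonyl carbon to the alpha carbon, the pyranone contracts to the dihydrofuran and leaves a carboxylate on C3 that can later be exchanged for the aryl group; the migrating carbon is flanked by O1 and a second oxygen, the pattern that migrates best.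

## Retrosynthesis

**21 from 20.** The five O–methyl bonds are cut last. Methyl ethers are the only masks that survive every step of the route, including the acidic oxidative key step, and all five fall to one reagent. The forward step has to cleave five ethers without losing the benzylic O1–C2 bond for good.

**20 from 16 and 19.** The biaryl bond between C6 and the benzofuran C2 is cut to the aryl triflate 16 and the boronate 19, which comes in one step from commercial 6-methoxybenzofuran 17. This coupling is placed late because by then the molecule has no base-sensitive ester, and the electron-rich benzofuran never meets the oxidant of the key step. It asks only for a Suzuki–Miyaura coupling of a protodeboronation-prone 2-heteroaryl boronate.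

**16 from 15 from 14.** The triflate is traced to the C6 phenol 15 and this to the benzyl ether 14. Benzyl is the one oxygen mask that can be removed in the presence of the four methyl ethers, so it marks the oxygen that becomes the coupling handle. Hydrogenolysis must stop before the cyclic benzylic O1–C2 bond is touched.

**14 from 12 and 13.** The C3–aryl bond is cut to the C3 carboxylic acid 11, activated as the N-acyloxyphthalimide 12, and 1-iodo-3,5-dimethoxybenzene 13. This cut is preferred to cuts at C2–aryl or C2–C3 because it leaves at C3 the carboxylate that the ring contraction delivers, and because the C3 radical is planar, so C2 alone decides the new configuration. The arylation is done before the triflate exists (nickel would insert into it) and before any warm basic step (the ester is gone early). 12 comes from ester 10 through acid 11.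

**10 from 7 (key disconnection).** The C3–C3a bond is cut and the ester carbon is put back into the ring between C3 and C3a, which gives the flavanone 7. The precursor loses one stereocentre and becomes a compound class for which catalytic asymmetric synthesis is established. The forward reaction has to oxidise C3, move ring A from C4 to C3 with the ester ending trans to the C2 aryl group, and leave C2 untouched; it passes through the enol ether 8 and the iodanyl ketal 9.

**7 from 5 and 6.** The C2–aryl bond is cut to the chromone 5 and 4-methoxyphenylboronic acid 6. This puts the only catalyst-controlled stereocentre in an enantioselective conjugate addition to a flat, achiral enone.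

**5 from 3 from 2 from 1.** The chromone C2 carbon is removed (it comes from a formamide acetal through enaminone 4), then the methyl and benzyl groups, which leads to 2,4,6-trihydroxyacetophenone 1. The three hydroxyls of 1 are told apart by hydrogen bonding to the acetyl group: the para one reacts first (2), then one of the two chelated ones (3), and the last closes the pyranone.

## Roads not taken

Alternative 1: The cut is O1–C2 together with the C3–H bond, leading to the achiral triarylethylene A1, in which ring A carries two equivalent ortho hydroxyls. A BINOL-derived chiral phosphoric acid would protonate the alkene at C3, the cation would be held as a para-quinone methide through the free hydroxyl of the C2 aryl ring, and an ortho hydroxyl would add to C2 in a 5-exo closure to give the trans trimethyl ether A2.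
- Merits: both stereocentres and the ring arise in one catalytic step from an alkene with no stereochemistry, no protecting group is needed on the two reacting oxygens, and only three methyl ethers remain to be cleaved. In step count and convergence this road is better than the chosen one.
- Weak points: the configuration-determining event is C-protonation of a weakly basic triaryl alkene at a carbon with no nearby binding site, which is at or beyond the acidity of phosphoric acids. The protonation is reversible, so the same acid can racemise C3. The quinone methide can also alkylate the electron-rich benzofuran or resorcinol rings.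
- Comparison: the chosen plan is longer but sets C2 by a documented asymmetric conjugate addition and C3 by substrate control, where Alternative 1 stakes the absolute configuration on an unprecedented protonation.

Alternative 2: The cut is C7a–O1 plus C3–C3a, giving the ortho-silylaryl triflate A3 as aryne source and the enantioenriched trans-stilbene oxide A4. CsF would release the aryne, the epoxide oxygen would add at the carbon meta to the methoxy group (C7a), and the aryl anion at C3a would take over the benzylic C3 as its C–O bond breaks, giving A5.
- Merits: the whole carbon skeleton is assembled from two pieces in one step, the methoxy group on the aryne directs the regiochemistry of oxygen attack, and asymmetric epoxidation of trans-stilbenes is well developed. It is more convergent than the chosen plan.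
- Weak points: insertion of an aryne into an epoxide C–O bond is barely established, and an epoxide oxygen is a poor nucleophile next to fluoride. The choice between the two benzylic C–O bonds rests only on the triflate deactivating C2, while the meta-dimethoxy ring hardly stabilises charge at C3. The aryl anion must replace oxygen at C3 from the same side in a four-centre arrangement or through a free cation, so neither the trans relationship nor the enantiomeric purity at C3 is secured. The aryl triflate costs an extra deprotection.
- Comparison: the chosen plan forms each bond by a reaction of known regio- and stereochemistry and pays for it with length.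

Alternative 3: The cut is C2–C3, leading to the diaryl diazomethane A6, whose ring A carries an ortho 4-methoxybenzyl ether. A chiral dirhodium tetracarboxylate such as Rh2(S-PTAD)4 or its mirror image (divalent rhodium) would form the diaryl carbene at C3, which inserts into the benzylic ether C–H to give the cis pentamethyl ether A7. Acid would then epimerise C2 through the benzylic cation to the trans compound, which is 20 of the present route.
- Merits: donor/donor carbene insertion into benzylic ether C–H bonds is a known way to cis-2,3-diaryl-dihydrobenzofurans with high enantioselectivity. Both centres are set in one catalytic step and 20 would be reached in clearly fewer steps. In step economy and in directness of stereocontrol this road is at least as good as the chosen one.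
- Weak points: the carbene carbon sits between two ortho oxygen substituents on ring A. The benzophenone hydrazone and its oxidation to A6 are therefore hindered, and the twisted, crowded carbene is a harder case than the mono-ortho substrates on which the method rests. The cis product needs an acid epimerisation at the fragile O1–C2 bond, and a diazo compound must be handled on scale.
- Comparison: against the shorter sequence the chosen plan sets a direct entry to the trans series, no diazo chemistry, catalysts and reagents of everyday use, and late, separate introduction of the two aryl groups. Its price is about four more steps and a radical arylation whose selectivity must be proven.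

Key step: step 5

Assumption: the pyridine-oxazoline palladium catalyst is taken to add the aryl group to the chromone with the same facial sense as to cyclic enones, which makes the (R)-ligand the one that gives the (2S)-flavanone 7; if the sense is opposite, the (S)-ligand is used.

## Route

Step 1
Reactants: 1 2,4,6-trihydroxyacetophenone
Product: 2 1-(4-benzyloxy-2,6-dihydroxyphenyl)ethanone
Conditions: BnBr (1.0 equiv), K2CO3 (1.1 equiv), DMF, 0 to 23 °C
Reagents that add atoms: benzyl bromide, BrCc1ccccc1
Why: Williamson etherification; the two ortho hydroxyls are hydrogen-bonded to the acetyl oxygen, so the para hydroxyl is the most acidic and most nucleophilic and is alkylated first, and one equivalent of halide limits double benzylation.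

Step 2
Reactants: 2 1-(4-benzyloxy-2,6-dihydroxyphenyl)ethanone
Product: 3 1-(4-benzyloxy-2-hydroxy-6-methoxyphenyl)ethanone
Conditions: Me2SO4 (1.05 equiv), K2CO3, acetone, 56 °C
Reagents that add atoms: dimethyl sulfate, COS(=O)(=O)OC
Why: Williamson etherification; after the first methylation the remaining hydroxyl is strongly chelated to the carbonyl and resists further alkylation, the classical partial methylation of phloroacetophenones.

Step 3
Reactants: 3 1-(4-benzyloxy-2-hydroxy-6-methoxyphenyl)ethanone
Product: 5 7-benzyloxy-5-methoxy-4H-chromen-4-one, via enaminone 4 (not isolated)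
Conditions: Me2NCH(OMe)2 (3 equiv), toluene, 100 °C; then conc. HCl, CH2Cl2, 40 °C
Reagents that add atoms: N,N-dimethylformamide dimethyl acetal, COC(OC)N(C)C
Why: Enaminone condensation at the acetyl methyl group followed by acid-promoted conjugate addition of the phenol and loss of dimethylamine, the standard enaminone route to 3-unsubstituted chromones.

Step 4
Reactants: 5 7-benzyloxy-5-methoxy-4H-chromen-4-one, 6 4-methoxyphenylboronic acid
Product: 7 (2S)-7-benzyloxy-5-methoxy-2-(4-methoxyphenyl)chroman-4-one
Conditions: Pd(OCOCF3)2 (5 mol %), (R)-4-tert-butyl-2-(pyridin-2-yl)-4,5-dihydrooxazole (6 mol %), NH4PF6 (30 mol %), H2O (5 equiv), 6 (2 equiv), ClCH2CH2Cl, 60 °C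
Reagents that add atoms: none
Why: Asymmetric conjugate addition of an arylboronic acid to a chromone under cationic divalent palladium; the aryl–palladium species inserts the C2=C3 bond on the face left open by the tert-butyl group of the ligand, which sets C2, and water protonates the palladium enolate so that palladium stays divalent.

Step 5
Reactants: 7 (2S)-7-benzyloxy-5-methoxy-2-(4-methoxyphenyl)chroman-4-one
Product: 10 methyl (2S,3S)-6-benzyloxy-4-methoxy-2-(4-methoxyphenyl)-2,3-dihydro-1-benzofuran-3-carboxylate, via methyl enol ether 8 (not isolated), via trans C3-iodanyl ketal 9 (not isolated)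
Conditions: PhI(OAc)2 (1.2 equiv), H2SO4 (0.5 equiv), HC(OMe)3/MeOH (1:1), 0 to 23 °C
Reagents that add atoms: methanol, CO
Why: This is the oxidative 1,2-aryl shift of an aryl ketone ketal with ring contraction, the reaction type known for flavanones with PhI(OAc)2 or Tl(NO3)3 in acidic methanol and trimethyl orthoformate. Acid and orthoformate turn the ketone into enol ether 8, whose C3 attacks the trivalent iodine centre from the face anti to the pseudo-equatorial C2 aryl group, and methanol captures the oxocarbenium ion to give ketal 9 with the iodane equatorial. In 9 the C3–I bond is antiperiplanar to the C4–C4a bond, so ring A shifts from C4 to C3 through a bridged arenium ion as iodobenzene leaves, and the dimethoxycarbenium ion left on the old C4 collapses to the methyl ester. The new C3–C3a bond forms with inversion at C3; the five-membered ring is closed by contraction of the six-membered one through this 1,2-shift, not by cyclisation of a chain. The ester therefore ends trans to the C2 aryl group, which is also the more stable epimer, so C3 is controlled by C2 through the anti approach of the iodane, and C2 itself is not touched. The step needs aryl migration to outrun methanolysis of the C–I bond, elimination to the flavone and a shift of the anisyl group from C2. The push of the two ketal oxygens and the migrating carbon flanked by O1 and the C5 methoxy group secure the first two, and the equatorial iodane is not antiperiplanar to the C2–aryl bond, which blocks the third. Only a small excess of oxidant at low temperature is used to keep the iodane away from the electron-rich ring A itself.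

Step 6
Reactants: 10 methyl (2S,3S)-6-benzyloxy-4-methoxy-2-(4-methoxyphenyl)-2,3-dihydro-1-benzofuran-3-carboxylate
Product: 11 (2S,3S)-6-benzyloxy-4-methoxy-2-(4-methoxyphenyl)-2,3-dihydro-1-benzofuran-3-carboxylic acid
Conditions: LiOH·H2O (3 equiv), THF/MeOH/H2O, 23 °C; then 1 M HCl
Reagents that add atoms: lithium hydroxide, [Li+].[OH-]
Why: Saponification by acyl–oxygen cleavage; the C2–O1 bond lies close to the nodal plane of the C3 ester enolate in the nearly flat five-membered ring, so expulsion of the aryloxide is stereoelectronically disfavoured, and the trans acid is the stable epimer; Me3SnOH in ClCH2CH2Cl is the non-basic reserve.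

Step 7
Reactants: 11 (2S,3S)-6-benzyloxy-4-methoxy-2-(4-methoxyphenyl)-2,3-dihydro-1-benzofuran-3-carboxylic acid
Product: 12 1,3-dioxoisoindolin-2-yl (2S,3S)-6-benzyloxy-4-methoxy-2-(4-methoxyphenyl)-2,3-dihydro-1-benzofuran-3-carboxylate
Conditions: N-hydroxyphthalimide (1.1 equiv), N,N'-diisopropylcarbodiimide (1.1 equiv), DMAP (10 mol %), CH2Cl2, 23 °C
Reagents that add atoms: N-hydroxyphthalimide, O=C1N(O)C(=O)c2ccccc12
Why: Steglich-type carbodiimide esterification to the redox-active ester; the configuration at C3 is of no consequence because it is erased in the next step.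

Step 8
Reactants: 12 1,3-dioxoisoindolin-2-yl (2S,3S)-6-benzyloxy-4-methoxy-2-(4-methoxyphenyl)-2,3-dihydro-1-benzofuran-3-carboxylate, 13 1-iodo-3,5-dimethoxybenzene
Product: 14 (2S,3S)-6-benzyloxy-3-(3,5-dimethoxyphenyl)-4-methoxy-2-(4-methoxyphenyl)-2,3-dihydro-1-benzofuran
Conditions: NiCl2(dme) (10 mol %), 4,4'-di-tert-butyl-2,2'-bipyridine (10 mol %), Zn (2 equiv), 13 (1.5 equiv), DMA, 23 °C
Reagents that add atoms: none
Why: Nickel-catalysed decarboxylative cross-electrophile coupling of an N-acyloxyphthalimide with an aryl iodide; single-electron reduction releases CO2 and the planar benzylic C3 radical, which is captured by the arylnickel species formed from 13 and zerovalent nickel, and reductive elimination forms the C3–aryl bond. The aryl group should be delivered to the face opposite the C2 aryl group, so C2 sets the trans (3S) configuration, and the C2–O1 bond is nearly orthogonal to the radical orbital, so ring opening by fragmentation is not expected.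

Step 9
Reactants: 14 (2S,3S)-6-benzyloxy-3-(3,5-dimethoxyphenyl)-4-methoxy-2-(4-methoxyphenyl)-2,3-dihydro-1-benzofuran
Product: 15 (2S,3S)-3-(3,5-dimethoxyphenyl)-4-methoxy-2-(4-methoxyphenyl)-2,3-dihydro-1-benzofuran-6-ol
Conditions: H2 (1 atm), 10% Pd/C, EtOAc/MeOH, 23 °C
Reagents that add atoms: none
Why: Hydrogenolysis of a benzyl aryl ether, which is much faster than cleavage of the cyclic, more hindered benzylic O1–C2 bond; the reaction is stopped when 14 is consumed.

Step 10
Reactants: 15 (2S,3S)-3-(3,5-dimethoxyphenyl)-4-methoxy-2-(4-methoxyphenyl)-2,3-dihydro-1-benzofuran-6-ol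
Product: 16 (2S,3S)-3-(3,5-dimethoxyphenyl)-4-methoxy-2-(4-methoxyphenyl)-2,3-dihydro-1-benzofuran-6-yl trifluoromethanesulfonate
Conditions: Tf2O (1.2 equiv), pyridine (3 equiv), CH2Cl2, 0 °C
Reagents that add atoms: trifluoromethanesulfonic anhydride, O=S(=O)(OS(=O)(=O)C(F)(F)F)C(F)(F)F
Why: O-sulfonylation of the only free phenol; the buffered, cold conditions do not ionise the benzylic ether.

Step 11
Reactants: 17 6-methoxybenzofuran
Product: 19 2-(6-methoxy-1-benzofuran-2-yl)-4,4,5,5-tetramethyl-1,3,2-dioxaborolane, via 2-lithio-6-methoxybenzofuran 18 (not isolated)
Conditions: n-BuLi (1.1 equiv), THF, −78 °C; then 2-isopropoxy-4,4,5,5-tetramethyl-1,3,2-dioxaborolane, −78 to 23 °C; aq. NH4Cl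
Reagents that add atoms: 2-isopropoxy-4,4,5,5-tetramethyl-1,3,2-dioxaborolane, CC(C)OB1OC(C)(C)C(C)(C)O1
Why: Deprotonation of benzofuran at C2, its most acidic position next to the ring oxygen, and trapping with a borate ester; the pinacol ester is chosen because it resists protodeboronation better than the free boronic acid.

Step 12
Reactants: 16 (2S,3S)-3-(3,5-dimethoxyphenyl)-4-methoxy-2-(4-methoxyphenyl)-2,3-dihydro-1-benzofuran-6-yl trifluoromethanesulfonate, 19 2-(6-methoxy-1-benzofuran-2-yl)-4,4,5,5-tetramethyl-1,3,2-dioxaborolane
Product: 20 (2S,3S)-3-(3,5-dimethoxyphenyl)-4-methoxy-6-(6-methoxy-1-benzofuran-2-yl)-2-(4-methoxyphenyl)-2,3-dihydro-1-benzofuran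
Conditions: PdCl2(dppf) (5 mol %), K3PO4 (3 equiv), 19 (1.5 equiv), 1,4-dioxane/H2O (10:1), 80 °C
Reagents that add atoms: none
Why: Suzuki–Miyaura coupling of an unhindered aryl triflate with a heteroaryl boronate through zerovalent palladium; no epimerisable or base-labile centre is left in 16, so the warm basic medium is harmless.

Step 13
Reactants: 20 (2S,3S)-3-(3,5-dimethoxyphenyl)-4-methoxy-6-(6-methoxy-1-benzofuran-2-yl)-2-(4-methoxyphenyl)-2,3-dihydro-1-benzofuran
Product: 21 (2S,3S)-3-(3,5-dihydroxyphenyl)-6-(6-hydroxy-1-benzofuran-2-yl)-2-(4-hydroxyphenyl)-2,3-dihydro-1-benzofuran-4-ol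
Conditions: BBr3 (10 equiv), CH2Cl2, −78 to 23 °C; then H2O, 0 °C
Reagents that add atoms: none
Why: Lewis-acid cleavage of the five aryl methyl ethers by complexation and bromide attack at methyl; neither stereocentre carries an acidic hydrogen, and should the O1–C2 bond open reversibly, re-closure by the C7a oxygen is steered back to trans by the untouched C3 centre, so the (2S,3S) configuration should be kept.

## Compound list

1 | 2,4,6-trihydroxyacetophenone | CC(=O)c1c(O)cc(O)cc1O | starting material
2 | 1-(4-benzyloxy-2,6-dihydroxyphenyl)ethanone | CC(=O)c1c(O)cc(OCc2ccccc2)cc1O | intermediate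
3 | 1-(4-benzyloxy-2-hydroxy-6-methoxyphenyl)ethanone | CC(=O)c1c(O)cc(OCc2ccccc2)cc1OC | intermediate
4 | (E)-1-(4-benzyloxy-2-hydroxy-6-methoxyphenyl)-3-(dimethylamino)prop-2-en-1-one | CN(C)/C=C/C(=O)c1c(O)cc(OCc2ccccc2)cc1OC | intermediate
5 | 7-benzyloxy-5-methoxy-4H-chromen-4-one | COc1cc(OCc2ccccc2)cc2occc(=O)c12 | intermediate
6 | 4-methoxyphenylboronic acid | COc1ccc(cc1)B(O)O | starting material
7 | (2S)-7-benzyloxy-5-methoxy-2-(4-methoxyphenyl)chroman-4-one | COc1ccc([C@@H]2CC(=O)c3c(OC)cc(OCc4ccccc4)cc3O2)cc1 | intermediate
8 | (2S)-7-benzyloxy-4,5-dimethoxy-2-(4-methoxyphenyl)-2H-chromene | COc1ccc([C@@H]2C=C(OC)c3c(OC)cc(OCc4ccccc4)cc3O2)cc1 | intermediate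
9 | (2R,3R)-3-[acetoxy(phenyl)-λ3-iodanyl]-7-benzyloxy-4,4,5-trimethoxy-2-(4-methoxyphenyl)chromane (iodane trans to the C2 aryl group) | COc1ccc([C@@H]2[C@@H](I(OC(C)=O)c5ccccc5)C(OC)(OC)c3c(OC)cc(OCc4ccccc4)cc3O2)cc1 | intermediate
10 | methyl (2S,3S)-6-benzyloxy-4-methoxy-2-(4-methoxyphenyl)-2,3-dihydro-1-benzofuran-3-carboxylate | COc1ccc([C@H]2Oc3cc(OCc4ccccc4)cc(OC)c3[C@@H]2C(=O)OC)cc1 | intermediate
11 | (2S,3S)-6-benzyloxy-4-methoxy-2-(4-methoxyphenyl)-2,3-dihydro-1-benzofuran-3-carboxylic acid | COc1ccc([C@H]2Oc3cc(OCc4ccccc4)cc(OC)c3[C@@H]2C(=O)O)cc1 | intermediate
12 | 1,3-dioxoisoindolin-2-yl (2S,3S)-6-benzyloxy-4-methoxy-2-(4-methoxyphenyl)-2,3-dihydro-1-benzofuran-3-carboxylate | COc1ccc([C@H]2Oc3cc(OCc4ccccc4)cc(OC)c3[C@@H]2C(=O)ON2C(=O)c3ccccc3C2=O)cc1 | intermediate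
13 | 1-iodo-3,5-dimethoxybenzene | COc1cc(I)cc(OC)c1 | starting material
14 | (2S,3S)-6-benzyloxy-3-(3,5-dimethoxyphenyl)-4-methoxy-2-(4-methoxyphenyl)-2,3-dihydro-1-benzofuran | COc1ccc([C@H]2Oc3cc(OCc4ccccc4)cc(OC)c3[C@@H]2c2cc(OC)cc(OC)c2)cc1 | intermediate
15 | (2S,3S)-3-(3,5-dimethoxyphenyl)-4-methoxy-2-(4-methoxyphenyl)-2,3-dihydro-1-benzofuran-6-ol | COc1ccc([C@H]2Oc3cc(O)cc(OC)c3[C@@H]2c2cc(OC)cc(OC)c2)cc1 | intermediate
16 | (2S,3S)-3-(3,5-dimethoxyphenyl)-4-methoxy-2-(4-methoxyphenyl)-2,3-dihydro-1-benzofuran-6-yl trifluoromethanesulfonate | COc1ccc([C@H]2Oc3cc(OS(=O)(=O)C(F)(F)F)cc(OC)c3[C@@H]2c2cc(OC)cc(OC)c2)cc1 | intermediate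
17 | 6-methoxybenzofuran | COc1ccc2ccoc2c1 | starting material
18 | 2-lithio-6-methoxybenzofuran | COc1ccc2cc([Li])oc2c1 | intermediate
19 | 2-(6-methoxy-1-benzofuran-2-yl)-4,4,5,5-tetramethyl-1,3,2-dioxaborolane | COc1ccc2cc(B3OC(C)(C)C(C)(C)O3)oc2c1 | intermediate
20 | (2S,3S)-3-(3,5-dimethoxyphenyl)-4-methoxy-6-(6-methoxy-1-benzofuran-2-yl)-2-(4-methoxyphenyl)-2,3-dihydro-1-benzofuran | COc1ccc([C@H]2Oc3cc(-c4cc5ccc(OC)cc5o4)cc(OC)c3[C@@H]2c2cc(OC)cc(OC)c2)cc1 | intermediate
21 | (2S,3S)-3-(3,5-dihydroxyphenyl)-6-(6-hydroxy-1-benzofuran-2-yl)-2-(4-hydroxyphenyl)-2,3-dihydro-1-benzofuran-4-ol | Oc1ccc([C@H]2Oc3cc(-c4cc5ccc(O)cc5o4)cc(O)c3[C@@H]2c2cc(O)cc(O)c2)cc1 | target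

## Step count and risk

Total: 13 steps. Longest linear sequence: 12 steps (steps 1 to 10, 12 and 13); step 11 is a one-step branch.

**Step 5 (key step).** Substitution or elimination at the C3–iodine bond may outrun aryl migration (capture by methanol, loss of the iodane toward the flavone, or a shift of the anisyl group from C2). The oxidant may also attack the very electron-rich ring A, and acid may open the pyranone ring and erode the configuration at C2. The fallback sets out from 7 and comes back at 10, and it separates oxidation from migration. 7 would be brominated at C3 with CuBr2 in EtOAc/CHCl3 to (2R,3R)-7-benzyloxy-3-bromo-5-methoxy-2-(4-methoxyphenyl)chroman-4-one F1, the 2,3-trans bromide. F1 would be converted into its dimethyl ketal with HC(OMe)3/MeOH and TsOH and treated with AgBF4, so that silver-assisted loss of bromide is accompanied by the same shift of ring A to give 10. Rearrangement of alpha-halo ketals of aryl ketones to arylacetic esters is established chemistry; no iodane is present, and the bromide leaves only with the help of the migrating ring.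

**Step 8.** The stabilised, hindered benzylic radical may dimerise or be reduced before nickel captures it. Beta-hydride elimination from the C3–nickel intermediate toward the aromatic benzofuran may compete with reductive elimination. Facial selectivity in the capture may be incomplete; the cis isomer would have to be separated, because acid equilibration moves C2, not C3, and would lead into the enantiomeric series. The fallback sets out from acid 11 and comes back at 14 without any new compound. The radical would be generated oxidatively from the carboxylate by metallaphotoredox coupling with 13 (Ir[dF(CF3)ppy]2(dtbbpy)PF6, NiCl2(dme), 4,4'-di-tert-butyl-2,2'-bipyridine, Cs2CO3, DMF, blue light). The radical then forms at low concentration, without zinc and without the activated ester, which disfavours dimerisation and reduction.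

**Step 13.** The hindered C4 ether may cleave incompletely while long exposure to BBr3 and the HBr set free on quenching opens the dihydrofuran at O1–C2, followed by elimination or alkylation of the electron-rich rings. The free pentaphenol may also be lost to air and silica. The fallback sets out from 20 and comes back at 21. The BBr3 treatment would be kept short and cold, the boron aryloxides quenched directly with Ac2O/pyridine, and the product isolated as (2S,3S)-3-(3,5-diacetoxyphenyl)-6-(6-acetoxy-1-benzofuran-2-yl)-2-(4-acetoxyphenyl)-2,3-dihydro-1-benzofuran-4-yl acetate F2. F2 can be chromatographed, partly methylated material can be separated and resubmitted, and the acetates would be removed with catalytic K2CO3 in MeOH at 0 °C. The last operation is then a near-neutral transesterification instead of an acidic work-up of the free polyphenol.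

**Step 4.** Turnover may be low because the peri methoxy group twists and deactivates the enone while the electron-rich boronic acid protodeboronates. The enantiomeric purity may be insufficient, or the flavanone may open to the chalcone under the warm, mildly acidic conditions. The fallback sets out from 3 and comes back at 7. Claisen–Schmidt condensation of 3 with 4-methoxybenzaldehyde (KOH, EtOH) would give (E)-1-(4-benzyloxy-2-hydroxy-6-methoxyphenyl)-3-(4-methoxyphenyl)prop-2-en-1-one F3. Cyclisation with NaOAc in refluxing EtOH would give racemic 7-benzyloxy-5-methoxy-2-(4-methoxyphenyl)chroman-4-one F4, and preparative chromatography on a chiral stationary phase would deliver 7. The unwanted (2R)-7-benzyloxy-5-methoxy-2-(4-methoxyphenyl)chroman-4-one F5 would be racemised with base through F3 and recycled.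

## Further compounds

F1 | step 5 | (2R,3R)-7-benzyloxy-3-bromo-5-methoxy-2-(4-methoxyphenyl)chroman-4-one | COc1ccc([C@@H]2[C@@H](Br)C(=O)c3c(OC)cc(OCc4ccccc4)cc3O2)cc1
F0 | step 8 | none | none
F2 | step 13 | (2S,3S)-3-(3,5-diacetoxyphenyl)-6-(6-acetoxy-1-benzofuran-2-yl)-2-(4-acetoxyphenyl)-2,3-dihydro-1-benzofuran-4-yl acetate | CC(=O)Oc1ccc([C@H]2Oc3cc(-c4cc5ccc(OC(C)=O)cc5o4)cc(OC(C)=O)c3[C@@H]2c2cc(OC(C)=O)cc(OC(C)=O)c2)cc1
F3 | step 4 | (E)-1-(4-benzyloxy-2-hydroxy-6-methoxyphenyl)-3-(4-methoxyphenyl)prop-2-en-1-one | COc1ccc(/C=C/C(=O)c2c(O)cc(OCc3ccccc3)cc2OC)cc1
F4 | step 4 | racemic 7-benzyloxy-5-methoxy-2-(4-methoxyphenyl)chroman-4-one | COc1ccc(C2CC(=O)c3c(OC)cc(OCc4ccccc4)cc3O2)cc1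
F5 | step 4 | (2R)-7-benzyloxy-5-methoxy-2-(4-methoxyphenyl)chroman-4-one | COc1ccc([C@H]2CC(=O)c3c(OC)cc(OCc4ccccc4)cc3O2)cc1
A1 | alternative 1 | 2-[1-(3,5-dimethoxyphenyl)-2-(4-hydroxyphenyl)ethenyl]-5-(6-methoxy-1-benzofuran-2-yl)benzene-1,3-diol | Oc1ccc(C=C(c2cc(OC)cc(OC)c2)c2c(O)cc(-c3cc4ccc(OC)cc4o3)cc2O)cc1
A2 | alternative 1 | 4-[(2S,3S)-3-(3,5-dimethoxyphenyl)-4-hydroxy-6-(6-methoxy-1-benzofuran-2-yl)-2,3-dihydro-1-benzofuran-2-yl]phenol | Oc1ccc([C@H]2Oc3cc(-c4cc5ccc(OC)cc5o4)cc(O)c3[C@@H]2c2cc(OC)cc(OC)c2)cc1
A3 | alternative 2 | 3-methoxy-5-(6-methoxy-1-benzofuran-2-yl)-2-(trimethylsilyl)phenyl trifluoromethanesulfonate | COc1cc(-c2cc3ccc(OC)cc3o2)cc(OS(=O)(=O)C(F)(F)F)c1[Si](C)(C)C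
A4 | alternative 2 | 4-[(2R,3R)-3-(3,5-dimethoxyphenyl)oxiran-2-yl]phenyl trifluoromethanesulfonate (trans epoxide, the configuration required if oxygen is replaced at C3 with retention) | FC(F)(F)S(=O)(=O)Oc1ccc([C@H]2O[C@@H]2c2cc(OC)cc(OC)c2)cc1
A5 | alternative 2 | 4-[(2S,3S)-3-(3,5-dimethoxyphenyl)-4-methoxy-6-(6-methoxy-1-benzofuran-2-yl)-2,3-dihydro-1-benzofuran-2-yl]phenyl trifluoromethanesulfonate | FC(F)(F)S(=O)(=O)Oc1ccc([C@H]2Oc3cc(-c4cc5ccc(OC)cc5o4)cc(OC)c3[C@@H]2c2cc(OC)cc(OC)c2)cc1
A6 | alternative 3 | 2-[diazo(3,5-dimethoxyphenyl)methyl]-1-methoxy-3-[(4-methoxyphenyl)methoxy]-5-(6-methoxy-1-benzofuran-2-yl)benzene | COc1ccc(COc2cc(-c3cc4ccc(OC)cc4o3)cc(OC)c2C(=[N+]=[N-])c2cc(OC)cc(OC)c2)cc1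
A7 | alternative 3 | (2R,3S)-3-(3,5-dimethoxyphenyl)-4-methoxy-6-(6-methoxy-1-benzofuran-2-yl)-2-(4-methoxyphenyl)-2,3-dihydro-1-benzofuran (cis) | COc1ccc([C@@H]2Oc3cc(-c4cc5ccc(OC)cc5o4)cc(OC)c3[C@@H]2c2cc(OC)cc(OC)c2)cc1
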